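**Assumption:** the target has no stereocentre or stereogenic double bond (it is achiral), so no enantiocontrol is needed; the linker is read from the SMILES as fourteen CH2 groups (C29H40O8).

**Retrosynthetic overview**
1. Cut both ring–CH2 bonds. The chain becomes a nucleophilic C14 α,ω-bis(alkyl-9-BBN) from tetradeca-1,13-diene; each hydroxyquinone becomes an electrophilic enolonium equivalent, namely its phenyliodonium ylide at the carbon that is normally the nucleophilic enol carbon.
2. The ring A ylide comes from the ring B ylide by O-methylation of its single free OH (ylide formation masks the other oxygen pair), which places OMe next to the ring methyl.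
3. The ring B ylide comes from 2,5-dihydroxy-3-methyl-1,4-benzoquinone and PhI(OAc)2; that quinone comes from methylhydroquinone and alkaline H2O2.
4. No ring is built: both six-membered rings come from methylhydroquinone; ring A is joined to the chain first and ring B second, in one pot.

**Route**

Step 1
Reactants: 1 2-methylbenzene-1,4-diol (methylhydroquinone)
Product: 3 2,5-dihydroxy-3-methyl-1,4-benzoquinone, via 2-methyl-1,4-benzoquinone 2 (not isolated)
Conditions: 30% aq. H2O2 (3.5 equiv), 50% aq. NaOH (12 equiv), 45–50 °C, 3 h; then conc. HCl, ice, filter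
Reagents that add atoms: hydrogen peroxide, OO
Why: Alkaline hydrogen-peroxide oxidation of a hydroquinone to a 2,5-dihydroxy-1,4-benzoquinone: after oxidation to 2, two rounds of hydroperoxide conjugate addition (nucleophilic epoxidation/ring opening) and re-oxidation install the two oxygens para to each other, which for a methyl quinone can only give 3; no stereocentre is formed.

Step 2
Reactants: 3 2,5-dihydroxy-3-methyl-1,4-benzoquinone
Product: 4 4-hydroxy-5-methyl-3,6-dioxo-2-(phenyliodonio)cyclohexa-1,4-dien-1-olate (ring B phenyliodonium ylide)
Conditions: PhI(OAc)2 (1.05 equiv), CH2Cl2/MeOH 4:1, 0 °C→rt, 2 h, dark; filter the precipitate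
Reagents that add atoms: (diacetoxyiodo)benzene, CC(=O)OI(OC(C)=O)c1ccccc1
Why: Iodonium ylide formation: the only ring C–H of 3, flanked by an enolic OH and a carbonyl (a cyclic 1,3-dicarbonyl-type C–H acid), condenses with the trivalent-iodine diacetate by ligand exchange and loss of two AcOH, leaving the hydroxyl next to the methyl group as the only free OH; no stereocentre is formed.

Step 3
Reactants: 4 ring B phenyliodonium ylide
Product: 5 4-methoxy-5-methyl-3,6-dioxo-2-(phenyliodonio)cyclohexa-1,4-dien-1-olate (ring A phenyliodonium ylide)
Conditions: TMSCHN2 (1.2 equiv, 2 M in hexanes), CH2Cl2/MeOH 4:1, 0 °C, 1 h, dark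
Reagents that add atoms: (trimethylsilyl)diazomethane, C[Si](C)(C)C=[N+]=[N-]
Why: Diazoalkane O-methylation of an acidic hydroxyquinone (vinylogous carboxylic acid): the single acidic OH protonates TMSCHN2 and the resulting vinylogous carboxylate is methylated (either of its two oxygens gives the same compound 5), while the oxido bound to the iodonium centre is too weakly nucleophilic to compete and the reaction stops once the acid is consumed; no stereocentre is formed.

Step 4
Reactants: 6 tetradeca-1,13-diene; 5 ring A phenyliodonium ylide; 4 ring B phenyliodonium ylide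
Product: 9 2-hydroxy-5-methoxy-6-methyl-3-[14-(2,5-dihydroxy-4-methyl-3,6-dioxocyclohexa-1,4-dien-1-yl)tetradecyl]-1,4-benzoquinone, via 1,14-bis(9-BBN)tetradecane 7 (not isolated), via 14-(9-BBN)tetradecyl ring-A quinone 8 (not isolated)
Conditions: 9-BBN (2.1 equiv), THF, 0 °C→rt, 6 h; then degassed 3 M aq. K3PO4 (6 equiv), PdCl2(dppf) ([1,1'-bis(diphenylphosphino)ferrocene]dichloropalladium, 10 mol%), DMF, 5 (0.7 equiv), rt, 3 h; then 4 (1.6 equiv), rt→35 °C, 8 h, Ar, dark; 1 M HCl, air; oxalic-acid-treated SiO2, then Sephadex LH-20
Reagents that add atoms: none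
Why: Proposed new method: each phenyliodonium ylide is the enolonium (α-cation) equivalent of the normally nucleophilic enol carbon of its hydroxyquinone, so zerovalent palladium inserts into the quinonyl–iodine bond of the trivalent-iodine zwitterion with loss of PhI, the phosphate-activated primary alkyl–9-BBN terminus of 7 (then of 8) transmetalates (dppf disfavouring β-hydride elimination) and reductive elimination forges the ring–CH2 bond, ring A first with the limiting ylide 5 and ring B second with excess 4 at a temperature where released PhI and thermal ylide rearrangement stay slow; the closest known reaction types are the palladium-catalysed Suzuki/Stille arylation of hydroxyquinone phenyliodonium ylides and the B-alkyl Suzuki–Miyaura coupling of alkenyl(aryl)iodonium salts; no stereocentre is formed.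

**Compound list**
1 | 2-methylbenzene-1,4-diol (methylhydroquinone) | Cc1cc(O)ccc1O | starting material
2 | 2-methyl-1,4-benzoquinone | CC1=CC(=O)C=CC1=O | intermediate
3 | 2,5-dihydroxy-3-methyl-1,4-benzoquinone | CC1=C(O)C(=O)C=C(O)C1=O | intermediate
4 | 4-hydroxy-5-methyl-3,6-dioxo-2-(phenyliodonio)cyclohexa-1,4-dien-1-olate (ring B phenyliodonium ylide, zwitterion) | CC1=C(O)C(=O)C([I+]c2ccccc2)=C([O-])C1=O | intermediate
5 | 4-methoxy-5-methyl-3,6-dioxo-2-(phenyliodonio)cyclohexa-1,4-dien-1-olate (ring A phenyliodonium ylide, zwitterion) | COC1=C(C)C(=O)C([O-])=C([I+]c2ccccc2)C1=O | intermediate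
6 | tetradeca-1,13-diene | C=CCCCCCCCCCCCC=C | starting material
7 | 1,14-bis(9-borabicyclo[3.3.1]nonan-9-yl)tetradecane | C1CCC2CCCC1B2CCCCCCCCCCCCCCB1C2CCCC1CCC2 | intermediate
8 | 3-[14-(9-borabicyclo[3.3.1]nonan-9-yl)tetradecyl]-2-hydroxy-5-methoxy-6-methyl-1,4-benzoquinone | COC1=C(C)C(=O)C(O)=C(CCCCCCCCCCCCCCB2C3CCCC2CCC3)C1=O | intermediate
9 | 2-hydroxy-5-methoxy-6-methyl-3-[14-(2,5-dihydroxy-4-methyl-3,6-dioxocyclohexa-1,4-dien-1-yl)tetradecyl]-1,4-benzoquinone (CNP0130251.0, achiral) | COC1=C(C)C(=O)C(O)=C(CCCCCCCCCCCCCCC2=C(O)C(=O)C(C)=C(O)C2=O)C1=O | target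

**Totals**
Total step count: 4. Longest linear sequence: 4 (1 → 3 → 4 → 5 → 9; ylide 4 serves both as precursor of 5 and as the second coupling partner).

**Steps most likely to fail, with fallbacks**

Step 4 is the riskiest. Alkyl transfer from a 9-BBN borane to a hydroxyquinone iodonium ylide is untested. The PhI that is released can compete for the borane. Ylide 4 reacts as its less electrophilic anion under the basic conditions. The hetero-coupling is statistical: with 0.7 equiv of 5 the ceiling is about 65% based on 5, and the two symmetrical homo-dimers must be separated. The fallback sets out from 5 and from the bis-borane 7 (generated from 6 as in step 4) and comes back to the route at 9. With 5 as the only electrophile (2.4 equiv; neutral, no acidic proton, no order-of-addition problem) both chain ends are coupled in one two-directional operation to give the symmetrical 3,3'-(tetradecane-1,14-diyl)bis(2-hydroxy-5-methoxy-6-methyl-1,4-benzoquinone) F1. One of its two vinylogous methyl esters is then saponified (0.5 M NaOH, EtOH/H2O, 40 °C, stopped at about one-third conversion, F1 recovered and recycled), which gives 9.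

Step 3 is the second risk. A diazoalkane has not been used on a trivalent-iodine zwitterion, and attack at iodine or at the iodine-bound oxido could compete. The fallback sets out from 3 and comes back at 5. Acid-catalysed double etherification (MeOH, cat. H2SO4, reflux) gives 2,5-dimethoxy-3-methyl-1,4-benzoquinone F2. Mono-saponification (1.0 equiv NaOH, MeOH/H2O, 0 °C→rt) then cleaves only the methoxy group whose carbon is flanked by the ring C–H, because the methoxy next to the methyl group is shielded and electronically deactivated; this gives 5-hydroxy-2-methoxy-3-methyl-1,4-benzoquinone F3. Treatment of F3 with PhI(OAc)2 (CH2Cl2, rt) gives 5.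

Step 1 is the third risk. The first hydroxylation of 2 can occur para to the methyl group, which is a dead end, and the electron-rich product can be over-oxidised, so the yield may be low. The fallback sets out from 2 (bought as such; it is a cheap catalogue compound) and comes back at 3. Oxidative bis-amination with 40% aq. MeNH2 (EtOH, air, rt) gives 3-methyl-2,5-bis(methylamino)-1,4-benzoquinone F4. Its two vinylogous amides are then hydrolysed (50% aq. H2SO4, 100 °C) to 3.

**Further compounds**
F1 | step 4 | 3,3'-(tetradecane-1,14-diyl)bis(2-hydroxy-5-methoxy-6-methyl-1,4-benzoquinone) | COC1=C(C)C(=O)C(O)=C(CCCCCCCCCCCCCCC2=C(O)C(=O)C(C)=C(OC)C2=O)C1=O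
F2 | step 3 | 2,5-dimethoxy-3-methyl-1,4-benzoquinone | COC1=CC(=O)C(OC)=C(C)C1=O
F3 | step 3 | 5-hydroxy-2-methoxy-3-methyl-1,4-benzoquinone | COC1=C(C)C(=O)C(O)=CC1=O
F4 | step 1 | 3-methyl-2,5-bis(methylamino)-1,4-benzoquinone | CNC1=CC(=O)C(NC)=C(C)C1=O
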